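**Retrosynthetic overview**
- The (Z)-butenoyl ketone is disconnected last to an S-ethyl thioester (Liebeskind–Srogl acylation); before that come esterification of the C5 hydroxyl and removal of a C1/C5 acetonide.
- Key disconnection: the C7–C11 bond of the α-methylidene lactone, made by O-acryloylation of a γ-hydroxy cycloheptenone and phosphine-catalysed Rauhut–Currier closure of the crude acrylate. Enabling feature: the lactone oxygen on C6 is γ to the C9 ketone (C6–C7=C8–C9=O), so C7 is an enone β-carbon five atoms from the acrylate α-carbon and the five-membered ring closes 5-exo, cis, on the seven-membered ring.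
- The cycloheptenone comes from an acyclic diene by ring-closing metathesis (C8=C9 methyl enol ether), selenoxide elimination to the C7=C8 enone and α′-methylation at C10.
- The diene comes from dimethyl L-tartrate acetonide: C5 from the chiral pool, C6 by reagent-controlled allylboration, quaternary C1 by anti alkylation of the dioxolane thioester enolate.
- Ring order: dioxolane (present from the start, temporary), then the seven-membered carbocycle (step 5), then the lactone (step 9).

Key step: step 9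

Remark: locants in the Why lines are C9 ring ketone, C10 its methyl-bearing α-carbon, C1 the carbinol carbon carrying the C2–C3=C4–C15 butenoyl chain, C5 the isovalerate carbon, C6 the lactone-oxygen carbon, C7 the ring-fusion carbon, C8 the ring CH2, C11/C12/C13 the lactone α-carbon, carbonyl and methylidene carbons; the allylboronate, 3-bromo-2-methoxypropene and (Z)-prop-1-enylboronic acid are taken as purchasable reagents.

Step 1
Reactants: 1 dimethyl (4R,5R)-2,2-dimethyl-1,3-dioxolane-4,5-dicarboxylate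
Product: 3 methyl (4R,5S)-5-[(1R)-1-hydroxybut-3-en-1-yl]-2,2-dimethyl-1,3-dioxolane-4-carboxylate, via aldehyde 2 (not isolated)
Conditions: iBu2AlH (1.05 equiv), PhMe, −78 °C; MeOH, aq. KNaC4H4O6; crude aldehyde, (S,S)-diisopropyl tartrate allylboronate, 4 Å molecular sieves, PhMe, −78 °C
Reagents that add atoms: diisopropyl (4S,5S)-2-allyl-1,3,2-dioxaborolane-4,5-dicarboxylate (CC(C)OC(=O)[C@H]1OB(CC=C)O[C@@H]1C(=O)OC(C)C)
Why: Half-reduction of one of the two homotopic esters stops at the aldehyde through the chelated aluminium hemiacetal, and Roush asymmetric allylboration with the (S,S)-tartrate reagent should deliver allyl to the Re face under reagent control (mismatched with the substrate bias), setting the C6 carbinol (R) syn to the C5 oxygen while the trans-dioxolane is kept.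

Step 2
Reactants: 3 methyl (4R,5S)-5-[(1R)-1-hydroxybut-3-en-1-yl]-2,2-dimethyl-1,3-dioxolane-4-carboxylate
Product: 4 methyl (4R,5R)-5-[(1R)-1-[tert-butyl(dimethyl)silyl]oxybut-3-en-1-yl]-2,2-dimethyl-1,3-dioxolane-4-carboxylate
Conditions: t-BuMe2SiCl, imidazole, DMF, 0 °C to rt
Reagents that add atoms: tert-butyl(chloro)dimethylsilane (CC(C)(C)[Si](C)(C)Cl)
Why: Silyl ether formation masks the C6 hydroxyl for the enolate steps that follow; no stereocentre is touched.

Step 3
Reactants: 4 methyl (4R,5R)-5-[(1R)-1-[tert-butyl(dimethyl)silyl]oxybut-3-en-1-yl]-2,2-dimethyl-1,3-dioxolane-4-carboxylate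
Product: 5 S-ethyl (4R,5R)-5-[(1R)-1-[tert-butyl(dimethyl)silyl]oxybut-3-en-1-yl]-2,2-dimethyl-1,3-dioxolane-4-carbothioate
Conditions: AlMe3, EtSH, CH2Cl2, 0 °C (Me2AlSEt formed in the flask); then 4, 0 °C to rt
Reagents that add atoms: ethanethiol (CCS)
Why: Ester-to-thioester exchange with dimethylaluminium ethanethiolate, formed in the flask from AlMe3 and EtSH with loss of methane, gives the acyl group that can be turned into the ketone at the very end under neutral conditions; the α-centre is not enolized.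

Step 4
Reactants: 5 S-ethyl (4R,5R)-5-[(1R)-1-[tert-butyl(dimethyl)silyl]oxybut-3-en-1-yl]-2,2-dimethyl-1,3-dioxolane-4-carbothioate
Product: 6 S-ethyl (4S,5S)-5-[(1R)-1-[tert-butyl(dimethyl)silyl]oxybut-3-en-1-yl]-4-(2-methoxyprop-2-en-1-yl)-2,2-dimethyl-1,3-dioxolane-4-carbothioate
Conditions: LiN(iPr)2, THF/DMPU, −78 °C; CH2=C(OMe)CH2Br, −78 to −40 °C
Reagents that add atoms: 3-bromo-2-methoxyprop-1-ene (COC(=C)CBr)
Why: Enolate alkylation of a dioxolane-4-carboxylic acid derivative (the tartrate acetonide enolate alkylation): the exocyclic enolate cannot expel the ring oxygen for stereoelectronic reasons, and the allylic bromide should enter anti to the bulky C5 side chain, which sets the quaternary C1 centre with the thioester cis to that chain.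

Step 5
Reactants: 6 S-ethyl (4S,5S)-5-[(1R)-1-[tert-butyl(dimethyl)silyl]oxybut-3-en-1-yl]-4-(2-methoxyprop-2-en-1-yl)-2,2-dimethyl-1,3-dioxolane-4-carbothioate
Product: 7 S-ethyl (3aS,8R,8aS)-8-[tert-butyl(dimethyl)silyl]oxy-5-methoxy-2,2-dimethyl-4,7,8,8a-tetrahydro-3aH-cyclohepta[d][1,3]dioxole-3a-carbothioate
Conditions: second-generation Grubbs catalyst RuCl2(=CHPh)(PCy3)(H2IMes) (5 mol%), CH2Cl2, 40 °C
Reagents that add atoms: none
Why: Ring-closing metathesis initiated at the terminal allyl group and closing onto the 1,1-disubstituted enol ether should form the seven-membered ring as its C8=C9 methyl enol ether with loss of ethene; no stereocentre is formed.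

Step 6
Reactants: 7 S-ethyl (3aS,8R,8aS)-8-[tert-butyl(dimethyl)silyl]oxy-5-methoxy-2,2-dimethyl-4,7,8,8a-tetrahydro-3aH-cyclohepta[d][1,3]dioxole-3a-carbothioate
Product: 9 S-ethyl (3aS,8R,8aS)-8-[tert-butyl(dimethyl)silyl]oxy-2,2-dimethyl-5-oxo-4,5,8,8a-tetrahydro-3aH-cyclohepta[d][1,3]dioxole-3a-carbothioate, via selenide 8 (not isolated)
Conditions: PhSeCl, pyridine, CH2Cl2, −78 °C; H2O; then 30% H2O2, 0 °C to rt
Reagents that add atoms: water (O)
Why: Electrophilic selenenylation of the enol ether can occur only at C8 and hydrolysis gives the α-selanyl ketone, whose selenoxide undergoes syn-elimination (selenoxide elimination) toward C7, the only neighbour with hydrogens, so the C7=C8 enone should form regiospecifically.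

Step 7
Reactants: 9 S-ethyl (3aS,8R,8aS)-8-[tert-butyl(dimethyl)silyl]oxy-2,2-dimethyl-5-oxo-4,5,8,8a-tetrahydro-3aH-cyclohepta[d][1,3]dioxole-3a-carbothioate
Product: 10 S-ethyl (3aS,4R,8R,8aS)-8-[tert-butyl(dimethyl)silyl]oxy-2,2,4-trimethyl-5-oxo-4,5,8,8a-tetrahydro-3aH-cyclohepta[d][1,3]dioxole-3a-carbothioate
Conditions: LiN(SiMe3)2, THF, −78 °C; MeI, −78 to −40 °C
Reagents that add atoms: iodomethane (CI)
Why: Kinetic α′-deprotonation of the enone at C10 and C-methylation of the cross-conjugated lithium dienolate (enolate alkylation) at low temperature, where loss of the C1 oxygen is slow because the trans-fused dioxolane holds the C1–O bond pseudo-equatorial and out of line with the enolate π-system; methyl iodide should approach anti to the pseudo-axial thioester on the neighbouring quaternary carbon, placing the C10 methyl cis to the C1 oxygen, and the centre stays open to base equilibration if the epimer forms.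

Step 8
Reactants: 10 S-ethyl (3aS,4R,8R,8aS)-8-[tert-butyl(dimethyl)silyl]oxy-2,2,4-trimethyl-5-oxo-4,5,8,8a-tetrahydro-3aH-cyclohepta[d][1,3]dioxole-3a-carbothioate
Product: 11 S-ethyl (3aS,4R,8R,8aS)-8-hydroxy-2,2,4-trimethyl-5-oxo-4,5,8,8a-tetrahydro-3aH-cyclohepta[d][1,3]dioxole-3a-carbothioate
Conditions: HF·pyridine, THF, 0 °C to rt
Reagents that add atoms: none
Why: Fluoride-mediated cleavage of the silyl ether frees the C6 hydroxyl; the acetonide and the thioester are stable to buffered HF and no stereocentre is affected.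

Step 9
Reactants: 11 S-ethyl (3aS,4R,8R,8aS)-8-hydroxy-2,2,4-trimethyl-5-oxo-4,5,8,8a-tetrahydro-3aH-cyclohepta[d][1,3]dioxole-3a-carbothioate
Product: 13 S-ethyl thioester of the acetonide-protected cis-fused α-methylidene-γ-butyrolactone (C1 S; C5 S; C6 R; C7 S; C10 R), via acrylate 12 (not isolated)
Conditions: acrylic anhydride, Et3N, DMAP (cat.), CH2Cl2, 0 °C; aq. NaHCO3 wash; crude acrylate, PBu3 (30 mol%), t-BuOH, CH2Cl2, rt
Reagents that add atoms: acrylic anhydride (C=CC(=O)OC(=O)C=C)
Why: After O-acylation of the C6 hydroxyl and removal of the acrylate salts, PBu3 adds reversibly to the acrylate β-carbon C13, the phosphonium enolate attacks the enone β-carbon C7 through its α-carbon C11, and proton transfer from C11 to C8 (helped by t-BuOH) followed by β-elimination of PBu3 frees the catalyst and leaves the C11=C13 methylidene. The closest known reaction type is the phosphine-catalysed intramolecular Rauhut–Currier cycloisomerization of acrylates of 4-hydroxy cyclic enones and dienones to cis-fused α-methylidene-γ-butyrolactones. The only ring closed is the lactone, by a 5-exo-trig closure in which the three-atom O–C12–C11 tether spans C6 and C7. The new stereocentre C7 is controlled by C6: the tether reaches C7 only when the C6–O bond is pseudo-axial, so C11 is delivered to the face that carries the oxygen and the ring fusion should be cis. The step needs chemoselectivity between two acceptors and site selectivity for C7, which the substrate secures because phosphine adducts of the ring enone have no five-membered pathway and revert, C7 is the only electrophilic carbon within reach of C11, and the thioester, dioxolane and C10 centre are inert to these neutral conditions.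

Step 10
Reactants: 13 S-ethyl thioester of the acetonide-protected cis-fused α-methylidene-γ-butyrolactone (C1 S; C5 S; C6 R; C7 S; C10 R)
Product: 14 S-ethyl (3aS,6R,7S,8S,8aR)-7,8-dihydroxy-6-methyl-3-methylidene-2,5-dioxooctahydro-2H-cyclohepta[b]furan-7-carbothioate
Conditions: CF3CO2H/H2O (9:1), 0 °C
Reagents that add atoms: none
Why: Acid-catalysed acetal hydrolysis of the strained trans-fused dioxolane releases the C1/C5 diol; the α-methylidene lactone, the thioester and the β-hydroxy ketone should tolerate cold aqueous acid and no stereocentre is affected.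

Step 11
Reactants: 14 S-ethyl (3aS,6R,7S,8S,8aR)-7,8-dihydroxy-6-methyl-3-methylidene-2,5-dioxooctahydro-2H-cyclohepta[b]furan-7-carbothioate
Product: 15 S-ethyl (3aS,6R,7S,8S,8aR)-7-hydroxy-6-methyl-3-methylidene-8-[(3-methylbutanoyl)oxy]-2,5-dioxooctahydro-2H-cyclohepta[b]furan-7-carbothioate
Conditions: (iPrCH2CO)2O, DMAP (cat.), pyridine, CH2Cl2, 0 °C
Reagents that add atoms: 3-methylbutanoic anhydride (CC(C)CC(=O)OC(=O)CC(C)C)
Why: DMAP-catalysed acylation should esterify the secondary C5 hydroxyl only, the tertiary C1 hydroxyl being too hindered, and the weak base avoids retro-aldol cleavage of the β-hydroxy ketone.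

Step 12
Reactants: 15 S-ethyl (3aS,6R,7S,8S,8aR)-7-hydroxy-6-methyl-3-methylidene-8-[(3-methylbutanoyl)oxy]-2,5-dioxooctahydro-2H-cyclohepta[b]furan-7-carbothioate
Product: 16 (3aS,6R,7S,8S,8aR)-7-[(2Z)-but-2-enoyl]-7-hydroxy-6-methyl-3-methylidene-2,5-dioxooctahydro-2H-cyclohepta[b]furan-8-yl 3-methylbutanoate
Conditions: (Z)-MeCH=CHB(OH)2, Pd2(dba)3 (5 mol%), P(2-furyl)3, Cu(O2C-2-thienyl) (1.5 equiv), THF, 50 °C
Reagents that add atoms: (Z)-prop-1-en-1-ylboronic acid (C/C=C\B(O)O)
Why: Liebeskind–Srogl coupling, in which zerovalent palladium inserts into the copper-activated C–S bond, the alkenylboronic acid transmetalates with retention of the Z geometry and reductive elimination gives the enone under neutral conditions that spare the lactone, the ring ketone, the ester and the tertiary alcohol.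

**Compound list**
1 | dimethyl (4R,5R)-2,2-dimethyl-1,3-dioxolane-4,5-dicarboxylate (dimethyl L-tartrate acetonide) | COC(=O)[C@@H]1OC(C)(C)O[C@H]1C(=O)OC | starting material
2 | methyl (4R,5R)-5-formyl-2,2-dimethyl-1,3-dioxolane-4-carboxylate | COC(=O)[C@@H]1OC(C)(C)O[C@H]1C=O | intermediate
3 | methyl (4R,5S)-5-[(1R)-1-hydroxybut-3-en-1-yl]-2,2-dimethyl-1,3-dioxolane-4-carboxylate | COC(=O)[C@@H]1OC(C)(C)O[C@H]1[C@H](O)CC=C | intermediate
4 | methyl (4R,5R)-5-[(1R)-1-[tert-butyl(dimethyl)silyl]oxybut-3-en-1-yl]-2,2-dimethyl-1,3-dioxolane-4-carboxylate | COC(=O)[C@@H]1OC(C)(C)O[C@H]1[C@H](O[Si](C)(C)C(C)(C)C)CC=C | intermediate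
5 | S-ethyl (4R,5R)-5-[(1R)-1-[tert-butyl(dimethyl)silyl]oxybut-3-en-1-yl]-2,2-dimethyl-1,3-dioxolane-4-carbothioate | CCSC(=O)[C@@H]1OC(C)(C)O[C@H]1[C@H](O[Si](C)(C)C(C)(C)C)CC=C | intermediate
6 | S-ethyl (4S,5S)-5-[(1R)-1-[tert-butyl(dimethyl)silyl]oxybut-3-en-1-yl]-4-(2-methoxyprop-2-en-1-yl)-2,2-dimethyl-1,3-dioxolane-4-carbothioate | CCSC(=O)[C@@]1(CC(OC)=C)OC(C)(C)O[C@H]1[C@H](O[Si](C)(C)C(C)(C)C)CC=C | intermediate
7 | S-ethyl (3aS,8R,8aS)-8-[tert-butyl(dimethyl)silyl]oxy-5-methoxy-2,2-dimethyl-4,7,8,8a-tetrahydro-3aH-cyclohepta[d][1,3]dioxole-3a-carbothioate | CCSC(=O)[C@]12CC(OC)=CC[C@@H](O[Si](C)(C)C(C)(C)C)[C@@H]1OC(C)(C)O2 | intermediate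
8 | S-ethyl (3aS,8R,8aS)-8-[tert-butyl(dimethyl)silyl]oxy-2,2-dimethyl-5-oxo-6-(phenylselanyl)hexahydro-3aH-cyclohepta[d][1,3]dioxole-3a-carbothioate (both epimers at the selenium-bearing carbon) | CCSC(=O)[C@]12CC(=O)C([Se]c3ccccc3)C[C@@H](O[Si](C)(C)C(C)(C)C)[C@@H]1OC(C)(C)O2 | intermediate
9 | S-ethyl (3aS,8R,8aS)-8-[tert-butyl(dimethyl)silyl]oxy-2,2-dimethyl-5-oxo-4,5,8,8a-tetrahydro-3aH-cyclohepta[d][1,3]dioxole-3a-carbothioate | CCSC(=O)[C@]12CC(=O)C=C[C@@H](O[Si](C)(C)C(C)(C)C)[C@@H]1OC(C)(C)O2 | intermediate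
10 | S-ethyl (3aS,4R,8R,8aS)-8-[tert-butyl(dimethyl)silyl]oxy-2,2,4-trimethyl-5-oxo-4,5,8,8a-tetrahydro-3aH-cyclohepta[d][1,3]dioxole-3a-carbothioate | CCSC(=O)[C@]12[C@@H](C)C(=O)C=C[C@@H](O[Si](C)(C)C(C)(C)C)[C@@H]1OC(C)(C)O2 | intermediate
11 | S-ethyl (3aS,4R,8R,8aS)-8-hydroxy-2,2,4-trimethyl-5-oxo-4,5,8,8a-tetrahydro-3aH-cyclohepta[d][1,3]dioxole-3a-carbothioate | CCSC(=O)[C@]12[C@@H](C)C(=O)C=C[C@@H](O)[C@@H]1OC(C)(C)O2 | intermediate
12 | S-ethyl (3aS,4R,8R,8aS)-8-(acryloyloxy)-2,2,4-trimethyl-5-oxo-4,5,8,8a-tetrahydro-3aH-cyclohepta[d][1,3]dioxole-3a-carbothioate | CCSC(=O)[C@]12[C@@H](C)C(=O)C=C[C@@H](OC(=O)C=C)[C@@H]1OC(C)(C)O2 | intermediate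
13 | S-ethyl thioester of the acetonide-protected cis-fused α-methylidene-γ-butyrolactone (C1 S; C5 S; C6 R; C7 S; C10 R) | CCSC(=O)[C@]12[C@@H](C)C(=O)C[C@H]3C(=C)C(=O)O[C@H]3[C@@H]1OC(C)(C)O2 | intermediate
14 | S-ethyl (3aS,6R,7S,8S,8aR)-7,8-dihydroxy-6-methyl-3-methylidene-2,5-dioxooctahydro-2H-cyclohepta[b]furan-7-carbothioate | CCSC(=O)[C@]1(O)[C@@H](C)C(=O)C[C@H]2C(=C)C(=O)O[C@H]2[C@@H]1O | intermediate
15 | S-ethyl (3aS,6R,7S,8S,8aR)-7-hydroxy-6-methyl-3-methylidene-8-[(3-methylbutanoyl)oxy]-2,5-dioxooctahydro-2H-cyclohepta[b]furan-7-carbothioate | CCSC(=O)[C@]1(O)[C@@H](C)C(=O)C[C@H]2C(=C)C(=O)O[C@H]2[C@@H]1OC(=O)CC(C)C | intermediate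
16 | (3aS,6R,7S,8S,8aR)-7-[(2Z)-but-2-enoyl]-7-hydroxy-6-methyl-3-methylidene-2,5-dioxooctahydro-2H-cyclohepta[b]furan-8-yl 3-methylbutanoate | C/C=C\C(=O)[C@]1(O)[C@@H](C)C(=O)C[C@H]2C(=C)C(=O)O[C@H]2[C@@H]1OC(=O)CC(C)C | target

Total step count: 12. Longest linear sequence: 12 steps (1 to 16).

**Steps most likely to fail**

Step 4. The thioester enolate may collapse to a ketene by loss of ethanethiolate before it meets the bromide, or may be alkylated with poor facial discrimination. The fallback sets out from 4: the same alkylation (LiN(iPr)2, THF/DMPU, −78 °C, 3-bromo-2-methoxypropene) is run on the ester enolate, the substrate class on which this anti alkylation is established, to give the methyl ester F1. The hindered ester is then cleaved with Me3SnOH (1,2-dichloroethane, 70 °C), which leaves the enol ether intact, to give the carboxylic acid F2. Coupling with EtSH (DCC, DMAP cat., CH2Cl2) comes back to the route at 6.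

Step 9. Turnover of the phosphine may stall if the phosphonium enolate is protonated before it cyclizes or if elimination of the phosphine from the cyclized adduct is slow; acrylate oligomerization and closure to the trans-fused lactone are further losses. The fallback sets out from 11: esterification with diethylphosphonoacetic acid (DCC, DMAP cat., CH2Cl2) gives the phosphonoacetate F3. Base (Cs2CO3, MeCN, 0 °C) should then bring about the 5-exo intramolecular Michael addition to the α-phosphono lactone F4. Horner–Wadsworth–Emmons olefination with aqueous formaldehyde and K2CO3 installs the methylidene and comes back to the route at 13.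

Step 12. Acyl transfer from the hindered α-hydroxy thioester to palladium may be slow, and the propenyl group may isomerize from Z to E during a sluggish coupling. The fallback sets out from 15: Fukuyama reduction (Et3SiH, Pd/CaCO3 poisoned with Pb(OAc)2, acetone) gives the aldehyde F5. Nozaki–Hiyama–Kishi addition of (Z)-1-iodoprop-1-ene (CrCl2, NiCl2 cat., DMSO) gives the allylic alcohol F6 as a mixture of carbinol epimers. Oxidation with Dess–Martin periodinane (NaHCO3, CH2Cl2, 0 °C) comes back to the route at 16.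

Further compounds
F1 | step 4 | methyl (4S,5S)-5-[(1R)-1-[tert-butyl(dimethyl)silyl]oxybut-3-en-1-yl]-4-(2-methoxyprop-2-en-1-yl)-2,2-dimethyl-1,3-dioxolane-4-carboxylate | COC(=O)[C@@]1(CC(OC)=C)OC(C)(C)O[C@H]1[C@H](O[Si](C)(C)C(C)(C)C)CC=C
F2 | step 4 | (4S,5S)-5-[(1R)-1-[tert-butyl(dimethyl)silyl]oxybut-3-en-1-yl]-4-(2-methoxyprop-2-en-1-yl)-2,2-dimethyl-1,3-dioxolane-4-carboxylic acid | OC(=O)[C@@]1(CC(OC)=C)OC(C)(C)O[C@H]1[C@H](O[Si](C)(C)C(C)(C)C)CC=C
F3 | step 9 | S-ethyl (3aS,4R,8R,8aS)-8-[2-(diethoxyphosphoryl)acetyl]oxy-2,2,4-trimethyl-5-oxo-4,5,8,8a-tetrahydro-3aH-cyclohepta[d][1,3]dioxole-3a-carbothioate | CCSC(=O)[C@]12[C@@H](C)C(=O)C=C[C@@H](OC(=O)CP(=O)(OCC)OCC)[C@@H]1OC(C)(C)O2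
F4 | step 9 | S-ethyl thioester of the acetonide-protected cis-fused α-(diethoxyphosphoryl)-γ-butyrolactone (both epimers at the phosphorus-bearing carbon) | CCSC(=O)[C@]12[C@@H](C)C(=O)C[C@H]3C(P(=O)(OCC)OCC)C(=O)O[C@H]3[C@@H]1OC(C)(C)O2
F5 | step 12 | (3aS,6R,7S,8S,8aR)-7-formyl-7-hydroxy-6-methyl-3-methylidene-2,5-dioxooctahydro-2H-cyclohepta[b]furan-8-yl 3-methylbutanoate | O=C[C@]1(O)[C@@H](C)C(=O)C[C@H]2C(=C)C(=O)O[C@H]2[C@@H]1OC(=O)CC(C)C
F6 | step 12 | (3aS,6R,7R,8S,8aR)-7-hydroxy-7-[(2Z)-1-hydroxybut-2-en-1-yl]-6-methyl-3-methylidene-2,5-dioxooctahydro-2H-cyclohepta[b]furan-8-yl 3-methylbutanoate (both carbinol epimers) | C/C=C\C(O)[C@]1(O)[C@@H](C)C(=O)C[C@H]2C(=C)C(=O)O[C@H]2[C@@H]1OC(=O)CC(C)C
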